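**Retrosynthetic overview**

1. The strategy rests on C12 of the five-membered ring (C8–C12): it is a tertiary allylic carbinol whose ring neighbour C11 is olefinic (C10=C11). The C11–C12 bond is therefore cut to a Z-vinyl iodide at C11 and a C12 ketone that already carries the (Z)-oct-2-enyl chain. This one ring is closed by an intramolecular Nozaki–Hiyama–Kishi reaction.
2. After ring closure: C9–OTBS becomes the C9 ketone, chlorine is put on C10 of the enone, and C7–OPMB becomes C7–OAc.
3. Open-chain precursor: C8–C9 comes from the dianion aldol of (R)-3-hydroxy-γ-butyrolactone with (Z)-3-iodoacrolein (C8 set trans to O7). O7 and O9 are told apart by lactone opening and a C6/C7 4-methoxybenzylidene acetal, which later leaves the PMB group on O7.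
4. C12–C13 comes from α-selective addition of (Z)-oct-2-enylbarium to the C12 aldehyde, C5=C6 from a Z-selective Wittig reaction at the C6 aldehyde, and C12 is oxidised to the ketone last.

Key step: step 17

Remark: prostanoid numbering is used for all intermediates (C1 ester carbon, C7 oxygenated side-chain carbon, C8–C12 ring carbons, C13–C20 octenyl chain).
Remark: the aldol of step 3 is assumed to give mainly the anti (9R) carbinol, which is the epimer drawn; C9 becomes a ketone in step 19, so its configuration does not reach the target.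

**Route**

Step 1
Reactants: 1 ethyl propiolate
Product: 2 ethyl (Z)-3-iodoprop-2-enoate
Conditions: NaI, AcOH, 70 °C
Reagents that add atoms: sodium iodide, [Na+].[I-]
Why: Conjugate hydroiodination of an ynoate, in which iodide and the proton add anti across the triple bond, so the Z-β-iodoacrylate should be the kinetic product.

Step 2
Reactants: 2 ethyl (Z)-3-iodoprop-2-enoate
Product: 3 (Z)-3-iodoprop-2-enal
Conditions: i-Bu2AlH (1.05 equiv), CH2Cl2, −78 °C; MeOH, then aq. potassium sodium tartrate, cold; dried solution used at once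
Reagents that add atoms: none
Why: Partial reduction of an ester, whose aluminium hemiacetal is stable at −78 °C and gives the aldehyde only on work-up; exclusion of acid, light and heat should keep the Z geometry.

Step 3
Reactants: 4 (R)-3-hydroxy-γ-butyrolactone; 3 (Z)-3-iodoprop-2-enal
Product: 6 (3R,4R)-4-hydroxy-3-[(1R,2Z)-1-hydroxy-3-iodoprop-2-en-1-yl]oxolan-2-one, via dilithio dianion 5 (not isolated)
Conditions: LiN(i-Pr)2 (2.2 equiv), THF, −78 to −40 °C; then 3, −78 °C; AcOH, −78 °C
Reagents that add atoms: none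
Why: Dianion aldol of a β-hydroxy lactone (Fráter–Seebach type), in which the lithium alkoxide cannot leave and so blocks β-elimination; the aldehyde adds to the enolate face opposite O7–Li, which sets C8 trans to O7, and the ring-fixed E enolate in a Zimmerman–Traxler chair should favour the anti carbinol at C9.

Step 4
Reactants: 6 aldol lactone
Product: 7 (2R,3R)-3,4-dihydroxy-2-[(1R,2Z)-1-hydroxy-3-iodoprop-2-en-1-yl]-N-methoxy-N-methylbutanamide
Conditions: MeNH(OMe)·HCl, AlMe3, CH2Cl2, 0 °C to rt; aq. potassium sodium tartrate; crude product used directly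
Reagents that add atoms: N,O-dimethylhydroxylamine hydrochloride, CNOC.Cl
Why: Aluminium amide aminolysis of a lactone (Weinreb amide formation) frees the primary O6–H without touching the three stereocentres, and immediate use of the crude triol should forestall relactonisation.

Step 5
Reactants: 7 Weinreb amide triol
Product: 8 Weinreb amide in which O6 and O7 are joined as a 2-(4-methoxyphenyl)-1,3-dioxolane (both acetal epimers), C9–OH free, C7, C8 and C9 as in 6
Conditions: 4-MeOC6H4CH(OMe)2 (1.3 equiv), PPTS (cat.), CH2Cl2, 0 °C to rt; Et3N quench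
Reagents that add atoms: 4-methoxybenzaldehyde dimethyl acetal, COc1ccc(C(OC)OC)cc1
Why: Acid-catalysed transacetalisation, which starts at the primary O6–H and closes onto O7 to the five-membered acetal, whereas a dioxane across the anti-related O7/O9 pair would need an axial substituent, so O9–H should stay free; the new acetal centre is uncontrolled and is erased in step 11.

Step 6
Reactants: 8 dioxolane Weinreb amide
Product: 9 C9 tert-butyldimethylsilyl ether of 8
Conditions: t-BuMe2SiOTf, 2,6-lutidine, CH2Cl2, −78 °C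
Reagents that add atoms: tert-butyldimethylsilyl triflate, CC(C)(C)[Si](C)(C)OS(=O)(=O)C(F)(F)F
Why: Silylation of the only free hydroxyl with a silyl triflate, which at −78 °C is fast for a hindered allylic alcohol and should leave the benzylidene acetal closed.

Step 7
Reactants: 9 silyl ether Weinreb amide
Product: 10 C12 aldehyde, 3-(tert-butyldimethylsilyloxy)-5-iodo-2-[2-(4-methoxyphenyl)-1,3-dioxolan-4-yl]pent-4-enal, Z olefin, C7, C8 and C9 as in 6
Conditions: i-Bu2AlH (1.5 equiv), THF, −78 °C; aq. potassium sodium tartrate; crude aldehyde used at once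
Reagents that add atoms: none
Why: Weinreb amide reduction, which stops at the aldehyde because the chelated tetrahedral aluminium intermediate survives until work-up; at −78 °C the acetal is not opened, and the epimerisable aldehyde is not chromatographed.

Step 8
Reactants: 11 (Z)-oct-2-en-1-ol
Product: 12 (Z)-1-chlorooct-2-ene
Conditions: N-chlorosuccinimide, Me2S, CH2Cl2, −20 to 0 °C
Reagents that add atoms: N-chlorosuccinimide, ClN1C(=O)CCC1=O
Why: Corey–Kim-type chlorination of an allylic alcohol, in which chloride displaces the alkoxysulfonium group at the primary carbon, so the Z olefin should be kept.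

Step 9
Reactants: 10 C12 aldehyde; 12 (Z)-1-chlorooct-2-ene
Product: 14 C12 homoallylic alcohol (both C12 epimers) bearing the (Z)-oct-2-enyl chain, dioxolane, C9–OTBS and Z-vinyl iodide unchanged, via (Z)-oct-2-enylbarium chloride 13 (not isolated)
Conditions: Ba (from BaI2 and 2 lithium biphenylide, THF, rt); 12 (slight excess over Ba), −78 °C; then 10, −78 °C; AcOH/THF, −78 °C
Reagents that add atoms: none
Why: Carbonyl addition of an allylic barium reagent, which at −78 °C keeps its Z geometry and reacts at the unsubstituted α-carbon to give the linear alcohol; the slight excess of chloride leaves no reducing metal for the C–I bond, and the uncontrolled C12 carbinol centre is erased in step 16.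

Step 10
Reactants: 14 C12 homoallylic alcohol
Product: 15 C12 triethylsilyl ether of 14
Conditions: Et3SiOTf, 2,6-lutidine, CH2Cl2, −78 °C
Reagents that add atoms: triethylsilyl triflate, CC[Si](CC)(CC)OS(=O)(=O)C(F)(F)F
Why: Silylation of a secondary alcohol, which masks O12 so that no aluminium alkoxide can steer the acetal opening of step 11 and so that C6 can be oxidised alone.

Step 11
Reactants: 15 bis-silyl ether acetal
Product: 16 C6 primary alcohol with the 4-methoxybenzyl (PMB) ether on O7, C9–OTBS, C12–OTES
Conditions: i-Bu2AlH (3 equiv), CH2Cl2, −78 to 0 °C; aq. potassium sodium tartrate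
Reagents that add atoms: none
Why: Reductive opening of a 4-methoxybenzylidene acetal, in which aluminium binds the less hindered primary O6, the C–O6 bond breaks and hydride is delivered to the oxocarbenium ion, which should leave PMB on the secondary O7.

Step 12
Reactants: 16 C6 primary alcohol
Product: 17 C6 aldehyde (α-PMB-oxy aldehyde)
Conditions: Dess–Martin periodinane, NaHCO3, CH2Cl2, 0 °C to rt; crude product used at once
Reagents that add atoms: none
Why: Dess–Martin oxidation of a primary alcohol under buffered, non-basic conditions, which should spare the α-alkoxy centre C7, both silyl ethers and the vinyl iodide.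

Step 13
Reactants: 17 C6 aldehyde; 18 (4-carboxybutyl)triphenylphosphonium bromide
Product: 20 (5Z)-carboxylic acid with the complete C1–C7 chain, via carboxylate ylide 19 (not isolated)
Conditions: 18, NaN(SiMe3)2 (2 equiv per 18), THF, 0 °C to rt; then 17, −78 to −20 °C; aq. NaH2PO4
Reagents that add atoms: none
Why: Wittig olefination with a non-stabilised ylide under lithium-free conditions, whose kinetically formed cis-oxaphosphetane gives the Z C5=C6 olefin; the low temperature and the absence of excess base should spare C7 and the Z-vinyl iodide.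

Step 14
Reactants: 20 carboxylic acid
Product: 21 methyl ester of 20
Conditions: Me3SiCHN2, MeOH/toluene, 0 °C
Reagents that add atoms: trimethylsilyldiazomethane, C[Si](C)(C)C=[N+]=[N-]
Why: Esterification of a carboxylic acid with a diazoalkane, a neutral method that touches no other group.

Step 15
Reactants: 21 methyl ester
Product: 22 C12 alcohol (both epimers) with C7–OPMB and C9–OTBS
Conditions: PPTS (cat.), MeOH/CH2Cl2, 0 °C
Reagents that add atoms: none
Why: Acid-catalysed methanolysis of a triethylsilyl ether, which is much faster than cleavage of the hindered secondary tert-butyldimethylsilyl ether at C9 and leaves the PMB ether alone.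

Step 16
Reactants: 22 C12 alcohol
Product: 23 methyl (5Z,11Z)-8-[(Z)-1-(tert-butyldimethylsilyloxy)-3-iodoprop-2-enyl]-7-(4-methoxybenzyloxy)-9-oxoheptadeca-5,11-dienoate (the C12 ketone in prostanoid numbering; C7, C8 as in the target)
Conditions: Dess–Martin periodinane, NaHCO3, CH2Cl2, 0 °C; used at once
Reagents that add atoms: none
Why: Dess–Martin oxidation of a homoallylic alcohol, whose neutral buffered medium should give the β,γ-unsaturated ketone without moving the olefin into conjugation and without β-alkoxide elimination.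

Step 17
Reactants: 23 iodo ketone
Product: 25 methyl (Z)-7-[5-(tert-butyldimethylsilyloxy)-2-hydroxy-2-[(Z)-oct-2-enyl]cyclopent-3-enyl]-7-(4-methoxybenzyloxy)hept-5-enoate (C7, C8, C12 as in the target; O9 cis to the C7 branch), via vinylchromium dichloride 24 (not isolated)
Conditions: CrCl2 (8 equiv), NiCl2 (2 mol %), degassed DMF, rt; aqueous work-up
Reagents that add atoms: none
Why: CrCl2 reduces NiCl2 to zerovalent nickel, which inserts into the C11–I bond with retention; the vinyl group then passes to trivalent chromium to give 24, which adds to the C12 carbonyl through a four-centred Cr–C11/C12=O array. The closest known reaction type is the intramolecular Nozaki–Hiyama–Kishi coupling of vinyl iodides with aldehydes and, less often, ketones. The cyclopentene ring (C8–C12) closes in the 5-exo-trig mode, and the Z geometry of the iodide becomes the ring olefin C10=C11. The new C12 centre is controlled by C8: chromium on O12 is also held by the ether oxygen of C7–OPMB in a six-membered chelate, and the octenyl CH2 lies away from the C7 branch, and both effects place O12 cis to C7. The step needs the ketone to react in preference to the methyl ester and must leave the β-alkoxy, β,γ-unsaturated ketone unchanged; the low basicity of the organochromium, the neutral medium and the intramolecular delivery should secure this.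

Step 18
Reactants: 25 cyclopentenol silyl ether
Product: 26 C9,C12-diol (C9 secondary allylic, C12 tertiary) with C7–OPMB
Conditions: Bu4NF, AcOH (1:1), THF, 0 °C to rt
Reagents that add atoms: none
Why: Fluoride-induced desilylation, buffered with acetic acid so that the methyl ester and the tertiary allylic alcohol are not exposed to base.

Step 19
Reactants: 26 diol
Product: 27 4-hydroxycyclopent-2-enone (C9 ketone, C10=C11, C12–OH) with C7–OPMB
Conditions: Dess–Martin periodinane, NaHCO3, CH2Cl2, 0 °C
Reagents that add atoms: none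
Why: Dess–Martin oxidation of the secondary allylic alcohol; the tertiary C12 alcohol cannot be oxidised and, unlike with pyridinium chlorochromate, is not transposed.

Step 20
Reactants: 27 enone
Product: 28 10-chloro enone with C7–OPMB
Conditions: PhICl2 (1.2 equiv), pyridine (3 equiv), CH2Cl2, 0 °C, dark
Reagents that add atoms: (dichloroiodo)benzene, ClI(Cl)c1ccccc1
Why: α-Chlorination of an enone by addition–elimination, in which a nucleophile adds at C11, the resulting enol is chlorinated at C10 and loss of the C11 group restores the enone; this polar path should be much faster at the enone than attack on the isolated Z olefins.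

Step 21
Reactants: 28 chloro enone PMB ether
Product: 29 C7 alcohol, methyl (Z)-7-[3-chloro-5-hydroxy-5-[(Z)-oct-2-enyl]-2-oxocyclopent-3-enyl]-7-hydroxyhept-5-enoate (C7, C8, C12 as in the target)
Conditions: DDQ (1.3 equiv), CH2Cl2/pH 7 phosphate buffer, 0 °C; used at once
Reagents that add atoms: none
Why: Oxidative cleavage of a 4-methoxybenzyl ether by hydride abstraction and hydrolysis of the oxocarbenium ion, a neutral method under which the β-hydroxy ketone should not undergo retro-aldol cleavage.

Step 22
Reactants: 29 C7 alcohol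
Product: 30 punaglandin 8 (7S,8R,12S in prostanoid numbering)
Conditions: Ac2O, pyridine, CH2Cl2, 0 °C
Reagents that add atoms: acetic anhydride, CC(=O)OC(C)=O
Why: Acetylation of the secondary C7 alcohol; the tertiary C12 alcohol does not react without an acyl-transfer catalyst, and the mild base at 0 °C should not eliminate the β-acetoxy group.

**Compound list**

1 | ethyl propiolate | CCOC(=O)C#C | starting material
2 | ethyl (Z)-3-iodoprop-2-enoate | CCOC(=O)/C=C\I | intermediate
3 | (Z)-3-iodoprop-2-enal | O=C/C=C\I | intermediate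
4 | (R)-3-hydroxy-γ-butyrolactone | O=C1C[C@@H](O)CO1 | starting material
5 | dilithio dianion of 4 (lithium alkoxide, lithium enolate) | [Li+].[Li+].[O-]C1=C[C@@H]([O-])CO1 | intermediate
6 | (3R,4R)-4-hydroxy-3-[(1R,2Z)-1-hydroxy-3-iodoprop-2-en-1-yl]oxolan-2-one | O=C1[C@H]([C@@H](O)/C=C\I)[C@@H](O)CO1 | intermediate
7 | (2R,3R)-3,4-dihydroxy-2-[(1R,2Z)-1-hydroxy-3-iodoprop-2-en-1-yl]-N-methoxy-N-methylbutanamide | CON(C)C(=O)[C@H]([C@@H](O)/C=C\I)[C@@H](O)CO | intermediate
8 | Weinreb amide 7 with O6/O7 as 2-(4-methoxyphenyl)-1,3-dioxolane (both acetal epimers), C9–OH free | CON(C)C(=O)[C@H]([C@@H](O)/C=C\I)[C@@H]1COC(c2ccc(OC)cc2)O1 | intermediate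
9 | C9 tert-butyldimethylsilyl ether of 8 | CON(C)C(=O)[C@H]([C@@H](O[Si](C)(C)C(C)(C)C)/C=C\I)[C@@H]1COC(c2ccc(OC)cc2)O1 | intermediate
10 | C12 aldehyde: (Z)-3-(tert-butyldimethylsilyloxy)-5-iodo-2-[2-(4-methoxyphenyl)-1,3-dioxolan-4-yl]pent-4-enal, C7, C8, C9 as in 6 | O=C[C@H]([C@@H](O[Si](C)(C)C(C)(C)C)/C=C\I)[C@@H]1COC(c2ccc(OC)cc2)O1 | intermediate
11 | (Z)-oct-2-en-1-ol | CCCCC/C=C\CO | starting material
12 | (Z)-1-chlorooct-2-ene | CCCCC/C=C\CCl | intermediate
13 | (Z)-oct-2-enylbarium chloride | CCCCC/C=C\C[Ba]Cl | intermediate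
14 | C12 homoallylic alcohol (both C12 epimers) with (Z)-oct-2-enyl chain, dioxolane, C9–OTBS, Z-vinyl iodide | CCCCC/C=C\CC(O)[C@H]([C@@H](O[Si](C)(C)C(C)(C)C)/C=C\I)[C@@H]1COC(c2ccc(OC)cc2)O1 | intermediate
15 | C12 triethylsilyl ether of 14 | CCCCC/C=C\CC(O[Si](CC)(CC)CC)[C@H]([C@@H](O[Si](C)(C)C(C)(C)C)/C=C\I)[C@@H]1COC(c2ccc(OC)cc2)O1 | intermediate
16 | C6 primary alcohol with C7–OPMB, C9–OTBS, C12–OTES | CCCCC/C=C\CC(O[Si](CC)(CC)CC)[C@H]([C@@H](O[Si](C)(C)C(C)(C)C)/C=C\I)[C@H](CO)OCc1ccc(OC)cc1 | intermediate
17 | C6 aldehyde with C7–OPMB, C9–OTBS, C12–OTES | CCCCC/C=C\CC(O[Si](CC)(CC)CC)[C@H]([C@@H](O[Si](C)(C)C(C)(C)C)/C=C\I)[C@H](C=O)OCc1ccc(OC)cc1 | intermediate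
18 | (4-carboxybutyl)triphenylphosphonium bromide | OC(=O)CCCC[P+](c1ccccc1)(c1ccccc1)c1ccccc1.[Br-] | starting material
19 | sodium 5-(triphenylphosphoranylidene)pentanoate (carboxylate ylide) | [Na+].[O-]C(=O)CCCC=P(c1ccccc1)(c1ccccc1)c1ccccc1 | intermediate
20 | (5Z)-acid with C7–OPMB, C9–OTBS, C12–OTES | CCCCC/C=C\CC(O[Si](CC)(CC)CC)[C@H]([C@@H](O[Si](C)(C)C(C)(C)C)/C=C\I)[C@H](/C=C\CCCC(=O)O)OCc1ccc(OC)cc1 | intermediate
21 | methyl ester of 20 | CCCCC/C=C\CC(O[Si](CC)(CC)CC)[C@H]([C@@H](O[Si](C)(C)C(C)(C)C)/C=C\I)[C@H](/C=C\CCCC(=O)OC)OCc1ccc(OC)cc1 | intermediate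
22 | C12 alcohol (both epimers), methyl ester, C7–OPMB, C9–OTBS | CCCCC/C=C\CC(O)[C@H]([C@@H](O[Si](C)(C)C(C)(C)C)/C=C\I)[C@H](/C=C\CCCC(=O)OC)OCc1ccc(OC)cc1 | intermediate
23 | methyl (5Z,11Z)-8-[(Z)-1-(tert-butyldimethylsilyloxy)-3-iodoprop-2-enyl]-7-(4-methoxybenzyloxy)-9-oxoheptadeca-5,11-dienoate | CCCCC/C=C\CC(=O)[C@@H]([C@H](/C=C\CCCC(=O)OC)OCc1ccc(OC)cc1)[C@H](/C=C\I)O[Si](C)(C)C(C)(C)C | intermediate
24 | vinylchromium dichloride derived from 23 (CrCl2 group in place of iodine at C11) | CCCCC/C=C\CC(=O)[C@@H]([C@H](/C=C\CCCC(=O)OC)OCc1ccc(OC)cc1)[C@H](/C=C\[Cr](Cl)Cl)O[Si](C)(C)C(C)(C)C | intermediate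
25 | methyl (Z)-7-[5-(tert-butyldimethylsilyloxy)-2-hydroxy-2-[(Z)-oct-2-enyl]cyclopent-3-enyl]-7-(4-methoxybenzyloxy)hept-5-enoate | CCCCC/C=C\C[C@@]1(O)C=C[C@H](O[Si](C)(C)C(C)(C)C)[C@@H]1[C@H](/C=C\CCCC(=O)OC)OCc2ccc(OC)cc2 | intermediate
26 | C9,C12-diol: methyl (Z)-7-[2,5-dihydroxy-2-[(Z)-oct-2-enyl]cyclopent-3-enyl]-7-(4-methoxybenzyloxy)hept-5-enoate | CCCCC/C=C\C[C@@]1(O)C=C[C@H](O)[C@@H]1[C@H](/C=C\CCCC(=O)OC)OCc2ccc(OC)cc2 | intermediate
27 | enone: methyl (Z)-7-[5-hydroxy-5-[(Z)-oct-2-enyl]-2-oxocyclopent-3-enyl]-7-(4-methoxybenzyloxy)hept-5-enoate | CCCCC/C=C\C[C@@]1(O)C=CC(=O)[C@@H]1[C@H](/C=C\CCCC(=O)OC)OCc2ccc(OC)cc2 | intermediate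
28 | chloro enone: methyl (Z)-7-[3-chloro-5-hydroxy-5-[(Z)-oct-2-enyl]-2-oxocyclopent-3-enyl]-7-(4-methoxybenzyloxy)hept-5-enoate | CCCCC/C=C\C[C@@]1(O)C=C(Cl)C(=O)[C@@H]1[C@H](/C=C\CCCC(=O)OC)OCc2ccc(OC)cc2 | intermediate
29 | methyl (Z)-7-[3-chloro-5-hydroxy-5-[(Z)-oct-2-enyl]-2-oxocyclopent-3-enyl]-7-hydroxyhept-5-enoate | CCCCC/C=C\C[C@@]1(O)C=C(Cl)C(=O)[C@@H]1[C@H](/C=C\CCCC(=O)OC)O | intermediate
30 | punaglandin 8 | CCCCC/C=C\C[C@@]1(O)C=C(Cl)C(=O)[C@@H]1[C@H](/C=C\CCCC(=O)OC)OC(C)=O | target

**Step count**

Total step count: 22. Longest linear sequence: 21 steps (steps 1–7 and 9–22, counted from ethyl propiolate).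

**Steps most likely to fail**

1. Step 17. The vinylchromium may add too slowly to the hindered, enolisable ketone, so that protodemetalation takes over, or the facial selectivity at C12 may be poor. The fallback closes the ring on an aldehyde and brings in the octenyl chain afterwards. It sets out from aldehyde 10. CrCl2 with catalytic NiCl2 in DMF closes the ring onto the aldehyde to give cyclopentenol F1. Dess–Martin oxidation gives the 4-silyloxycyclopent-2-enone F2. (Z)-Oct-2-enylbarium chloride 13 adds 1,2 at −78 °C from the face away from the C8 and C9 substituents, which sets C12 as in the target and gives the tertiary alcohol F3. Et3SiOTf/2,6-lutidine gives the bis-silyl ether F4. i-Bu2AlH opens the acetal to the primary alcohol F5 with PMB on O7. Dess–Martin oxidation gives the aldehyde F6, the Wittig reaction with ylide 19 gives the acid F7, and Me3SiCHN2 gives the methyl ester F8. Bu4NF/AcOH then removes both silyl groups and the route is rejoined at diol 26.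

2. Step 20. Electrophilic chlorine may also attack the two isolated Z olefins or the anisyl ring. The fallback brings in oxygen as a nucleophile and chlorine as chloride, and sets out from enone 27. t-BuOOH/DBU in CH2Cl2 at 0 °C (Weitz–Scheffer epoxidation, which only the electron-poor C10=C11 bond undergoes) gives the epoxy ketone F9. Dry HCl in Et2O/THF opens the epoxide with chloride at C10, the carbon next to the ketone and away from the quaternary C12, to give the chlorohydrin F10. F10 loses water across C10–C11 under the same acid, and the route is rejoined at chloro enone 28.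

3. Step 9. The allylbarium reagent may lose its α or Z selectivity, or residual reducing metal may cleave the C–I bond. The fallback is an allylboration free of base and metal, and sets out from aldehyde 10. Commercial (E)-oct-2-en-1-ol with ClCO2Me/pyridine gives methyl (E)-oct-2-enyl carbonate F11. Borylation with bis(pinacolato)diboron under CuCl/Xantphos/KOt-Bu catalysis proceeds in the SN2' sense to racemic oct-1-en-3-ylboronic acid pinacol ester F12. F12 adds to 10 in CH2Cl2 at rt through a six-membered chair transition state in which the α-pentyl group is axial, which should give mainly the linear (Z)-homoallylic alcohol; any E isomer would be removed on AgNO3-impregnated silica. The route is rejoined at alcohol 14.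

**Further compounds**

F1 | step 17 | cyclopentenol from ring closure of aldehyde 10 (both C12 epimers), C9–OTBS, dioxolane on C8 | OC1C=C[C@H](O[Si](C)(C)C(C)(C)C)[C@@H]1[C@@H]3COC(c2ccc(OC)cc2)O3
F2 | step 17 | 4-(tert-butyldimethylsilyloxy)-5-[2-(4-methoxyphenyl)-1,3-dioxolan-4-yl]cyclopent-2-enone | O=C1C=C[C@H](O[Si](C)(C)C(C)(C)C)[C@@H]1[C@@H]3COC(c2ccc(OC)cc2)O3
F3 | step 17 | tertiary C12 alcohol with (Z)-oct-2-enyl chain, C9–OTBS, dioxolane on C8 | CCCCC/C=C\C[C@@]1(O)C=C[C@H](O[Si](C)(C)C(C)(C)C)[C@@H]1[C@@H]3COC(c2ccc(OC)cc2)O3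
F4 | step 17 | C12 triethylsilyl ether of F3 | CCCCC/C=C\C[C@@]1(O[Si](CC)(CC)CC)C=C[C@H](O[Si](C)(C)C(C)(C)C)[C@@H]1[C@@H]3COC(c2ccc(OC)cc2)O3
F5 | step 17 | C6 primary alcohol with C7–OPMB, C9–OTBS, C12–OTES | CCCCC/C=C\C[C@@]1(O[Si](CC)(CC)CC)C=C[C@H](O[Si](C)(C)C(C)(C)C)[C@@H]1[C@H](CO)OCc2ccc(OC)cc2
F6 | step 17 | C6 aldehyde with C7–OPMB, C9–OTBS, C12–OTES | CCCCC/C=C\C[C@@]1(O[Si](CC)(CC)CC)C=C[C@H](O[Si](C)(C)C(C)(C)C)[C@@H]1[C@H](C=O)OCc2ccc(OC)cc2
F7 | step 17 | (5Z)-acid with C7–OPMB, C9–OTBS, C12–OTES | CCCCC/C=C\C[C@@]1(O[Si](CC)(CC)CC)C=C[C@H](O[Si](C)(C)C(C)(C)C)[C@@H]1[C@H](/C=C\CCCC(=O)O)OCc2ccc(OC)cc2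
F8 | step 17 | methyl ester of F7 | CCCCC/C=C\C[C@@]1(O[Si](CC)(CC)CC)C=C[C@H](O[Si](C)(C)C(C)(C)C)[C@@H]1[C@H](/C=C\CCCC(=O)OC)OCc2ccc(OC)cc2
F9 | step 20 | 10,11-epoxy ketone from enone 27 (epoxide face not defined) | CCCCC/C=C\C[C@@]1(O)C2OC2C(=O)[C@@H]1[C@H](/C=C\CCCC(=O)OC)OCc3ccc(OC)cc3
F10 | step 20 | 10-chloro-11-hydroxy ketone (chlorohydrin, C10 and C11 not defined) | CCCCC/C=C\C[C@@]1(O)C(O)C(Cl)C(=O)[C@@H]1[C@H](/C=C\CCCC(=O)OC)OCc3ccc(OC)cc3
F11 | step 9 | methyl (E)-oct-2-enyl carbonate | CCCCC/C=C/COC(=O)OC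
F12 | step 9 | 4,4,5,5-tetramethyl-2-(oct-1-en-3-yl)-1,3,2-dioxaborolane (racemic) | CCCCCC(C=C)B1OC(C)(C)C(C)(C)O1
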